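Start with the easy step: multiply the charges. The flask holds c(reagent) = 0.300 M, south held 0.450 M, and you hold each constant (pseudo-first-order).

- south: substrate 0.18 M; reagent 2.5 equiv; run made earlier
- flask: substrate 0.12 M; reagent 2.50 equiv; time 2.0 d

south run (percent of the substrate charged)

| time / h | side product / % | target / % |
|---|---|---|
| 0.417 | 0 | 4 |
| 1.33 | 0 | 17 |
| 2.00 | 2 | 25 |
| 3.00 | 0 | 25 |
| 5.00 | 4 | 44 |

(scatter of a reading: 2 percentage points)

- ratio of side product to target at 6.0 min
- ratio of side product to target at 2.0 d

Suppose, as south's early zeros allow, that side product comes from something that builds up in proportion to time. Its rate then goes as c(reagent)·t, which integrates to c(reagent)·t squared, while target grows as t. The ratio therefore follows one number: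

N = c(reagent)·t in the flask / c(reagent)·t at south's last reading = 0.0133 at 6.0 min

N, the reagent exposure relative to south's last reading, multiplies south's read ratio s = 0.0909, a reading with 2 percentage points of scatter on its 4%.

ratio at 6.0 min = s·N = 0.00121

ratio at 2.0 d = s·6.40 = 0.582

Is one number enough? Early, yes: 6.0 min lies far inside south's run. Late, no: read as first-order decay of substrate, target's climb gives 5.57 substrate lifetimes in 2.0 d, so growth in proportion to time cannot last that long, and my second value is a rough extrapolation, not a bound in either direction.

The forecast gave 0.03 (0 to 0.12) and 0.2 (0.03 to 1.2), remarking: “The zeros at early times lean slightly towards the consecutive route, but weakly.”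

The flask gives 0.00154 at 6.0 min and 0.360 at 2.0 d, the second less than my extrapolated value.

    substrate → intermediate A (k = 1.53 × 10⁻⁵ s⁻¹)
    substrate → target (k = 3.64 × 10⁻⁵ s⁻¹)
    intermediate A ⇌ intermediate B (K = 0.430, k = 2.18 × 10⁻⁵ s⁻¹)
    reagent + intermediate A → side product (k = 6.80 × 10⁻⁵ M⁻¹ s⁻¹)

Divided by N, the flask's early ratio gives 0.116; a neighbour flask at 1.50 equiv of reagent, with N = 0.00800, stores 9.25 × 10⁻⁴ and gives 0.116. In the flask, intermediate A is made 1.94 times as fast as it is used up at 0.155 d. At 2.00 d that made-to-used rate ratio is 0.360, with substrate down to 0.0132% and 2.73% of intermediate A standing.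

(The numbers in the tables stem from a simulated flask with made-up constants; noise was put on by code.)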